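(The data are calculated for an exercise; noise was put on by code.)

The constants of E are not given, so I read one from the runs: its lifetime, the time of a reading divided by ln(charge over what is left).

| flask | E | X | temperature | remark | time |
|---|---|---|---|---|---|
| dawn | 0.50 mM | 1.2 equiv | −20 °C | run made earlier |  |
| autumn | 1 mM | 1.2 equiv | −20 °C | run made earlier |  |
| maple | 0.50 mM | 1.20 equiv |  | everything together at the start at −40 °C, warmed to −20 °C at 1.0 min | 2.5 min |
| ash | 0.50 mM | 1.20 equiv (fed, over 1.0 min) | −20 °C | all else is in the flask from the start; the feed brings no volume worth counting | 2.5 min |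
| alder | 0.50 mM | 1.20 equiv (fed, over 1.0 min) |  | the addition at −40 °C, then warmed to −20 °C; the feed brings no volume worth counting | 2.5 min |
| larch | 0.50 mM (fed, over 1.0 min) | 1.20 equiv | −20 °C | all else is in the flask from the start; the feed brings no volume worth counting | 2.5 min |

dawn run (percent of the E charged)

| time / min | G / % | Q / % | E / % |
|---|---|---|---|
| 0.667 | 45.7 | 30.2 | 1.5 |
| 1.33 | 46.8 | 42.1 | 0.7 |
| 2.00 | 46.9 | 48.7 | 0 |
| 2.50 | 47.9 | 50.3 | 0 |

autumn run (percent of the E charged)

| time / s | G / % | Q / % | E / % |
|---|---|---|---|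
| 10.0 | 48.0 | 11.0 | 3.7 |
| 12.0 | 49.0 | 12.9 | 2.3 |
| 30.0 | 54.1 | 25.7 | 1.3 |

(each reading ± 0.5 percentage points)

- percent here means E units held: one G counts as two
- the earlier runs do not show what temperature does; that part of a forecast is a guess

- the flask that comes out highest in amount of G, in percent of the E charged, or "all alike" when all lie within 1.5 percentage points (maple / ash / alder / larch / all alike)
- G at the end, in percent of the E charged, maple
- G at the end, in percent of the E charged, ash
- G at the end, in percent of the E charged, alder
- G at the end, in percent of the E charged, larch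

In the autumn table, the first row (3.7 % of E at 10.0 s) gives 3.03 s, and the second row gives 3.18 s. The third row gives 6.91 s and the first dawn row 9.53 s, both longer, with E at 1.3 % and 1.5 %. So these later readings do not follow one lifetime, and I keep the earliest row.

So I take 3.03 s, though it was read at 1 mM of E and these flasks hold 0.50 mM. By charge E is the limiting reagent, and at −20 °C the feed of 1.0 min is far longer than this lifetime, holding 19.8 lifetimes. In one lifetime, the feed in ash brings 5.05 % of its X.

Whether E waits for X I do not read from the runs: my assumption is that it does not, so I put ash near dawn's final G of 47.9 %. A second consequence is that mean [E] over the feed is the charge times the lifetime over the feed time, 0.0253 mM, in ash and larch alike. What the cold does to the lifetime is a guess.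

The forecast names ash: maple 51 %, ash 80 % (72 % to 87 %), alder 70 %, larch 44 %, with the words “A rough stepwise estimate gives ash about 80%”. My reckoning puts ash well below that.

Of the four flasks alder comes out highest, at 60.6 %; maple gives 54.3 %, ash 51.1 %, larch 38.1 %.

    E → J (k = 0.219 s⁻¹, Ea = 63.0 kJ mol⁻¹)
    E + X ⇌ Z (K = 1330 M⁻¹, k = 90.5 M⁻¹ s⁻¹, Ea = 38.0 kJ mol⁻¹, ΔH = −33.0 kJ mol⁻¹)
    X + J → Q (k = 52.2 M⁻¹ s⁻¹, Ea = 43.0 kJ mol⁻¹)
    X + Z ⇌ D (K = 640 M⁻¹, k = 15.6 M⁻¹ s⁻¹, Ea = 41.0 kJ mol⁻¹, ΔH = −29.0 kJ mol⁻¹)
    E + J → G (k = 540 M⁻¹ s⁻¹, Ea = 38.0 kJ mol⁻¹)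
    (constants at −20 °C)

Ash ends 29 percentage points below the forecast. Over the first 1.0 min, mean [E] is 0.0283 mM in ash and 0.0279 mM in larch, where the lifetime of 3.03 s gave 0.0253 mM.

A neighbour of alder holds 0.300 equiv of X, a quarter of alder's. My lifetime has no X in it, so G there should stay near alder's 60.6 %. The neighbour gives 65.3 %, with 20.9 % of J at the end.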